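**Retrosynthetic overview**

1. The target (17, C3 = R as read from the SMILES) comes from its tris-MOM ether 16 by acetal cleavage.
2. Ring A is the only ring formed; rings B, C and D are bought as 4-oxygenated benzenes. The strategy rests on this feature: ring A carbons C3', C2', C1' (with its methoxy) and C6', the ketone carbon and the ring B styryl unit are together the carbon skeleton of 4-methoxy-6-styryl-2-pyranone 4. Only C4' and C5' are missing, and they are the α-carbon and the carbonyl carbon of ester 13, whose β-carbon is the C3 stereocentre.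
3. Ring A is therefore disconnected at C4'–C3' (enolate acylation at the lactone carbonyl) and C5'–C6' (Claisen condensation).
4. Ester 13 comes from enoate 12 and alkenylboronic acid 7 by rhodium/BINAP 1,4-addition, which sets C3. Enoate 12 comes from acid 8; 7 and 4 both come from aldehyde 2 (4 also needs pyranone 3).

Key step: step 9

Assumption: the known sense of induction of rhodium/BINAP with (E)-enoates, in which the (S)-ligand delivers the carbon group to the 2si face, is taken to hold for the styryl group. (R)-BINAP is therefore specified for the (S)-ester 13; if the first run shows the opposite sense, (S)-BINAP is used instead.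

Numbering used: ring A carbons carry primed locants, C1' (OMe), C2' (H), C3' (OH), C4' (bears the stereocentre C3), C5' (OH), C6' (acyl). The heptanoid chain runs from C1 (on ring C) to C7 (on ring D); ring B sits on the enone.

**Route**

Step 1
Reactants: 1 4-hydroxybenzaldehyde
Product: 2 4-(methoxymethoxy)benzaldehyde
Conditions: MOMCl, K2CO3, acetone, 0 °C → rt
Reagents that add atoms: chloromethyl methyl ether, COCCl
Why: O-alkylation of the phenoxide by the reactive α-chloro ether (Williamson-type MOM protection) should be clean, the aldehyde being inert to carbonate.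

Step 2
Reactants: 2 4-(methoxymethoxy)benzaldehyde; 3 4-methoxy-6-methyl-2H-pyran-2-one
Product: 4 4-methoxy-6-[(E)-2-[4-(methoxymethoxy)phenyl]ethenyl]-2H-pyran-2-one
Conditions: Mg(OMe)2, MeOH, reflux; then H2O
Reagents that add atoms: none
Why: Vinylogous aldol condensation, in which Mg(OMe)2 deprotonates the C6 methyl group (vinylogous to the lactone carbonyl) and dehydration of the adduct gives the conjugated E-styrylpyranone, the standard way to 6-styryl-4-methoxy-2-pyranones.

Step 3
Reactants: 2 4-(methoxymethoxy)benzaldehyde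
Product: 5 1-ethynyl-4-(methoxymethoxy)benzene
Conditions: dimethyl (1-diazo-2-oxopropyl)phosphonate, K2CO3, MeOH, 0 °C → rt
Reagents that add atoms: dimethyl (1-diazo-2-oxopropyl)phosphonate, COP(=O)(OC)C(=[N+]=[N-])C(C)=O
Why: Seyferth–Gilbert homologation in its Ohira–Bestmann form converts a non-enolisable aryl aldehyde into the terminal alkyne under mild carbonate conditions that leave the MOM ether untouched.

Step 4
Reactants: 5 1-ethynyl-4-(methoxymethoxy)benzene
Product: 7 [(E)-2-[4-(methoxymethoxy)phenyl]ethenyl]boronic acid, via catechol alkenylboronate 6 (not isolated)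
Conditions: catecholborane, THF, 65 °C; then H2O, rt
Reagents that add atoms: catecholborane, B1Oc2ccccc2O1; water, O
Why: Syn hydroboration of the terminal alkyne places boron on the terminal carbon and so gives the E-alkenylboronate, which water hydrolyses to the crystalline boronic acid.

Step 5
Reactants: 8 5-(4-hydroxyphenyl)pentanoic acid
Product: 9 methoxymethyl 5-[4-(methoxymethoxy)phenyl]pentanoate
Conditions: MOMCl (2.5 equiv), K2CO3, acetone, 0 °C → rt
Reagents that add atoms: chloromethyl methyl ether, COCCl
Why: Phenoxide and carboxylate are both alkylated by the α-chloro ether, so one operation protects the phenol and activates the acid as an ester for the reduction that follows.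

Step 6
Reactants: 9 methoxymethyl 5-[4-(methoxymethoxy)phenyl]pentanoate
Product: 10 5-[4-(methoxymethoxy)phenyl]pentan-1-ol
Conditions: LiAlH4, THF, 0 °C; then H2O, aq. NaOH
Reagents that add atoms: none
Why: Hydride reduction of the ester to the primary alcohol removes the MOM ester group as methanol while the aryl MOM ether, an acetal, is inert to LiAlH4.

Step 7
Reactants: 10 5-[4-(methoxymethoxy)phenyl]pentan-1-ol
Product: 12 methyl (E)-7-[4-(methoxymethoxy)phenyl]hept-2-enoate, via aldehyde 11 (not isolated)
Conditions: TEMPO (10 mol %), PhI(OAc)2, CH2Cl2, rt; then Ph3P=CHCO2Me, rt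
Reagents that add atoms: methyl (triphenylphosphoranylidene)acetate, COC(=O)C=P(c1ccccc1)(c1ccccc1)c1ccccc1
Why: Oxoammonium oxidation stops at the aldehyde, which the stabilised ylide traps in the same flask (Wittig reaction) to give the E-enoate; any Z isomer is to be removed by chromatography because it would erode the selectivity of step 8.

Step 8
Reactants: 12 methyl (E)-7-[4-(methoxymethoxy)phenyl]hept-2-enoate; 7 [(E)-2-[4-(methoxymethoxy)phenyl]ethenyl]boronic acid
Product: 13 methyl (3S)-7-[4-(methoxymethoxy)phenyl]-3-[(E)-2-[4-(methoxymethoxy)phenyl]ethenyl]heptanoate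
Conditions: Rh(acac)(C2H4)2 (3 mol %), (R)-BINAP (3.3 mol %), 7 (3 equiv, in portions), 1,4-dioxane/H2O 10:1, 100 °C
Reagents that add atoms: none
Why: Hayashi–Miyaura asymmetric 1,4-addition, in which the styryl–rhodium/(R)-BINAP species should carbometalate the enoate on the face that is re at C2 and si at C3 and so set C3 as S under ligand control (enantiomeric purity to be checked by chiral HPLC), with water releasing the ester from the rhodium enolate.

Step 9
Reactants: 13 methyl (3S)-7-[4-(methoxymethoxy)phenyl]-3-[(E)-2-[4-(methoxymethoxy)phenyl]ethenyl]heptanoate; 4 4-methoxy-6-[(E)-2-[4-(methoxymethoxy)phenyl]ethenyl]-2H-pyran-2-one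
Product: 16 (E)-1-[3-[(1E,3R)-1,7-bis[4-(methoxymethoxy)phenyl]hept-1-en-3-yl]-2,4-dihydroxy-6-methoxyphenyl]-3-[4-(methoxymethoxy)phenyl]prop-2-en-1-one, via lithium ester enolate 14 (not isolated), via ring-opened keto ester 15 (not isolated)
Conditions: LiN(i-Pr)2 (1.05 equiv), THF, −78 °C; 4 (1.1 equiv) in THF, −78 → −10 °C; then Mg(OMe)2 (2 equiv), MeOH, 0 → 40 °C; aq. HCl to pH 5, 0 °C
Reagents that add atoms: none
Why: Proposed new method: the lithium enolate 14 should add as a hard nucleophile to the enol-lactone carbonyl of 4 (bond C4'–C3'), and collapse of the tetrahedral alkoxide expels the ring oxygen as the conjugated enolate of the cinnamoyl ketone, giving 15 with the new acyl group and the CH2 group still cis on the methoxy enol ether as they were in the pyranone ring. The enolate carbon so released (future C6') then attacks the methyl ester in a magnesium-templated 6-(enolexo)-exo-trig Claisen condensation (bond C5'–C6'), and loss of methoxide followed by enolisation aromatises ring A, which makes the sequence irreversible. The closest known reactions are the Mg(OMe)2-mediated Claisen cyclisation of 3,5,7-triketo esters and of 6-(2-oxoalkyl)-4-hydroxy-2-pyranones to acylphloroglucinols and the carbanion-induced ring transformations of 2-pyranones into arenes; new here is that an ester enolate opens the pyranone and its own ester group then serves as the Claisen acceptor. No stereocentre is formed: C3 is not deprotonated in 13, 15 or 16 under these conditions and is carried through unchanged, its descriptor changing from S to R only because ring A outranks the styryl group. The step needs acylation at the lactone carbonyl in preference to conjugate addition at pyranone C6, pyranone C4 or the styryl terminus of 4, which the hard lithium enolate at −78 °C and the enol-ester character of the lactone should favour. It also needs Claisen and not aldol closure, which should hold because magnesium chelation of the β-keto ester keeps the ester carbonyl electrophilic, the hindered tertiary C–H at C4' is slow to be removed, and attack of C4' on the ketone would create a quaternary carbon that cannot aromatise and therefore reverts.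

Step 10
Reactants: 16 (E)-1-[3-[(1E,3R)-1,7-bis[4-(methoxymethoxy)phenyl]hept-1-en-3-yl]-2,4-dihydroxy-6-methoxyphenyl]-3-[4-(methoxymethoxy)phenyl]prop-2-en-1-one
Product: 17 (E)-1-[3-[(1E,3R)-1,7-bis(4-hydroxyphenyl)hept-1-en-3-yl]-2,4-dihydroxy-6-methoxyphenyl]-3-(4-hydroxyphenyl)prop-2-en-1-one
Conditions: aq. HCl (2 M), MeOH, 25–40 °C; NaHCO3 quench
Reagents that add atoms: none
Why: Acid-catalysed acetal exchange with methanol cleaves the three aryl MOM ethers under conditions mild enough that the chalcone, the styryl alkene and the allylic-benzylic stereocentre should persist.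

**Compound list**

1 | 4-hydroxybenzaldehyde | O=Cc1ccc(O)cc1 | starting material
2 | 4-(methoxymethoxy)benzaldehyde | COCOc1ccc(C=O)cc1 | intermediate
3 | 4-methoxy-6-methyl-2H-pyran-2-one | COc1cc(=O)oc(C)c1 | starting material
4 | 4-methoxy-6-[(E)-2-[4-(methoxymethoxy)phenyl]ethenyl]-2H-pyran-2-one | COc1cc(=O)oc(/C=C/c2ccc(OCOC)cc2)c1 | intermediate
5 | 1-ethynyl-4-(methoxymethoxy)benzene | C#Cc1ccc(OCOC)cc1 | intermediate
6 | 2-[(E)-2-[4-(methoxymethoxy)phenyl]ethenyl]-1,3,2-benzodioxaborole | COCOc1ccc(/C=C/B2Oc3ccccc3O2)cc1 | intermediate (not isolated)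
7 | [(E)-2-[4-(methoxymethoxy)phenyl]ethenyl]boronic acid | COCOc1ccc(/C=C/B(O)O)cc1 | intermediate
8 | 5-(4-hydroxyphenyl)pentanoic acid | OC(=O)CCCCc1ccc(O)cc1 | starting material
9 | methoxymethyl 5-[4-(methoxymethoxy)phenyl]pentanoate | COCOC(=O)CCCCc1ccc(OCOC)cc1 | intermediate
10 | 5-[4-(methoxymethoxy)phenyl]pentan-1-ol | OCCCCCc1ccc(OCOC)cc1 | intermediate
11 | 5-[4-(methoxymethoxy)phenyl]pentanal | O=CCCCCc1ccc(OCOC)cc1 | intermediate (not isolated)
12 | methyl (E)-7-[4-(methoxymethoxy)phenyl]hept-2-enoate | COC(=O)/C=C/CCCCc1ccc(OCOC)cc1 | intermediate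
13 | methyl (3S)-7-[4-(methoxymethoxy)phenyl]-3-[(E)-2-[4-(methoxymethoxy)phenyl]ethenyl]heptanoate | COC(=O)C[C@@H](/C=C/c1ccc(OCOC)cc1)CCCCc1ccc(OCOC)cc1 | intermediate
14 | lithium enolate of 13 | [Li+].COC([O-])=C[C@@H](/C=C/c1ccc(OCOC)cc1)CCCCc1ccc(OCOC)cc1 | intermediate (not isolated)
15 | methyl (4E,8E)-2-[(1E,3R)-1,7-bis[4-(methoxymethoxy)phenyl]hept-1-en-3-yl]-5-methoxy-9-[4-(methoxymethoxy)phenyl]-3,7-dioxonona-4,8-dienoate (C2 epimers, drawn as the neutral keto form, present as its enolate) | COC(=O)C(C(=O)/C=C(/OC)CC(=O)/C=C/c1ccc(OCOC)cc1)[C@@H](/C=C/c1ccc(OCOC)cc1)CCCCc1ccc(OCOC)cc1 | intermediate (not isolated)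
16 | (E)-1-[3-[(1E,3R)-1,7-bis[4-(methoxymethoxy)phenyl]hept-1-en-3-yl]-2,4-dihydroxy-6-methoxyphenyl]-3-[4-(methoxymethoxy)phenyl]prop-2-en-1-one | COc1cc(O)c([C@@H](/C=C/c2ccc(OCOC)cc2)CCCCc2ccc(OCOC)cc2)c(O)c1C(=O)/C=C/c1ccc(OCOC)cc1 | intermediate
17 | (E)-1-[3-[(1E,3R)-1,7-bis(4-hydroxyphenyl)hept-1-en-3-yl]-2,4-dihydroxy-6-methoxyphenyl]-3-(4-hydroxyphenyl)prop-2-en-1-one | COc1cc(O)c([C@@H](/C=C/c2ccc(O)cc2)CCCCc2ccc(O)cc2)c(O)c1C(=O)/C=C/c1ccc(O)cc1 | target

**Step count**

Total: 10 steps. Longest linear sequence: 6 steps (steps 5, 6, 7, 8, 9, 10 from acid 8; the branch from 1 through steps 1, 3, 4, 8, 9, 10 is equally long).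

**Steps most likely to fail**

1. Step 9 (proposed new method). The enolate may add in conjugate fashion to the ring positions 6 or 4 or to the styryl terminus of the pyranone instead of acylating at the lactone carbonyl. The sequence may also stall after ring opening, with the open-chain keto ester reverting by retro-Claisen cleavage under methoxide instead of closing.

   Fallback, known chemistry, setting out from boronic acid 7 and aldehyde 2 and returning at target 17. Ring A is taken from a commercial arene instead of being built. 5-Methoxyresorcinol is protected (MOMCl, K2CO3, acetone) as 1-methoxy-3,5-bis(methoxymethoxy)benzene F1. Directed lithiation between the two MOM ethers (n-BuLi, THF, 0 °C) gives [4-methoxy-2,6-bis(methoxymethoxy)phenyl]lithium F2, and DMF converts it into 4-methoxy-2,6-bis(methoxymethoxy)benzaldehyde F3. 4-(4-Hydroxyphenyl)butan-2-one is protected in the same way as 4-[4-(methoxymethoxy)phenyl]butan-2-one F4. Claisen–Schmidt condensation of F3 with F4 at the methyl group (NaOH, EtOH/H2O) gives (E)-1-[4-methoxy-2,6-bis(methoxymethoxy)phenyl]-5-[4-(methoxymethoxy)phenyl]pent-1-en-3-one F5. Hayashi–Miyaura addition of 7 to F5 with Rh(acac)(C2H4)2 and (S)-BINAP gives (5R,6E)-5-[4-methoxy-2,6-bis(methoxymethoxy)phenyl]-1,7-bis[4-(methoxymethoxy)phenyl]hept-6-en-3-one F6. The ligand is (S) here because the β-substituent and the carbonyl arm have exchanged roles relative to step 8. The ketone is removed through the tosylhydrazone of that ketone F7 (TsNHNH2, EtOH; then catecholborane, CHCl3, 0 °C, and NaOAc·3H2O, reflux) to give 2-[(1E,3R)-1,7-bis[4-(methoxymethoxy)phenyl]hept-1-en-3-yl]-5-methoxy-1,3-bis(methoxymethoxy)benzene F8. Directed ortho-lithiation of F8 between the methoxy group and a MOM ether of ring A (n-BuLi, THF, −20 °C; the two free ring A positions are equivalent by constitution) gives the ring A aryllithium of F8 F9. Acylation with (E)-N-methoxy-N-methyl-3-[4-(methoxymethoxy)phenyl]prop-2-enamide F10 gives the pentakis-MOM ether of the target F11. F10 is made from 2 by Horner–Wadsworth–Emmons reaction with diethyl [2-(methoxy(methyl)amino)-2-oxoethyl]phosphonate and NaH. Cleavage of all five MOM ethers of F11 under the conditions of step 10 gives 17.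

2. Step 8. Protodeboronation of the alkenylboronic acid at 100 °C may outrun the slow carbometalation of the enoate, and facial discrimination with the small methyl ester may be incomplete.

   Fallback, setting out from enoate 12 and boronic acid 7 and returning at ester 13. Stereocontrol is moved from the catalyst to a covalently bound oxazolidinone auxiliary. 12 is saponified (LiOH, THF/H2O) to (E)-7-[4-(methoxymethoxy)phenyl]hept-2-enoic acid F12. It is activated (pivaloyl chloride, Et3N, THF, −20 °C) as the mixed pivalic anhydride of that acid F13 and coupled with the lithium salt of (R)-4-phenyloxazolidin-2-one (n-BuLi) to give (R)-3-[(E)-7-[4-(methoxymethoxy)phenyl]hept-2-enoyl]-4-phenyloxazolidin-2-one F14. 7 is converted with N-bromosuccinimide (MeCN, 0 °C, retention) into 1-[(E)-2-bromoethenyl]-4-(methoxymethoxy)benzene F15, and Mg turnings in THF give [(E)-2-[4-(methoxymethoxy)phenyl]ethenyl]magnesium bromide F16. With CuBr·SMe2 (THF, −78 → −20 °C), F16 adds to F14 anti to the phenyl group of the magnesium-chelated syn-s-cis imide to give (R)-3-[(3S)-7-[4-(methoxymethoxy)phenyl]-3-[(E)-2-[4-(methoxymethoxy)phenyl]ethenyl]heptanoyl]-4-phenyloxazolidin-2-one F17. NaOMe in MeOH at 0 °C releases 13 and the auxiliary.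

3. Step 10. While the three MOM ethers are being cleaved, the acid may promote oxa-Michael closure of the 2'-hydroxychalcone to the flavanone, or addition of a ring A hydroxyl to the electron-rich styryl alkene (chroman formation).

   Fallback, setting out from 16 and returning at 17. The protecting groups are exchanged under non-protic conditions instead of being solvolysed. Trimethylsilyl triflate and 2,2'-bipyridyl in CH2Cl2 at 0 °C convert the aryl MOM ethers into silyl ethers, giving the tris(trimethylsilyl) ether of the target F18 (the ring A hydroxyls may be silylated as well). Water at neutral pH then frees all phenols to give 17 without exposure to Brønsted acid.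

**Further compounds**

F1 | step 9 | 1-methoxy-3,5-bis(methoxymethoxy)benzene | COCOc1cc(OC)cc(OCOC)c1
F2 | step 9 | [4-methoxy-2,6-bis(methoxymethoxy)phenyl]lithium | COCOc1cc(OC)cc(OCOC)c1[Li]
F3 | step 9 | 4-methoxy-2,6-bis(methoxymethoxy)benzaldehyde | COCOc1cc(OC)cc(OCOC)c1C=O
F4 | step 9 | 4-[4-(methoxymethoxy)phenyl]butan-2-one | CC(=O)CCc1ccc(OCOC)cc1
F5 | step 9 | (E)-1-[4-methoxy-2,6-bis(methoxymethoxy)phenyl]-5-[4-(methoxymethoxy)phenyl]pent-1-en-3-one | COCOc1ccc(CCC(=O)/C=C/c2c(OCOC)cc(OC)cc2OCOC)cc1
F6 | step 9 | (5R,6E)-5-[4-methoxy-2,6-bis(methoxymethoxy)phenyl]-1,7-bis[4-(methoxymethoxy)phenyl]hept-6-en-3-one | COc1cc(OCOC)c([C@@H](/C=C/c2ccc(OCOC)cc2)CC(=O)CCc2ccc(OCOC)cc2)c(OCOC)c1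
F7 | step 9 | tosylhydrazone of F6 | COc1cc(OCOC)c([C@@H](/C=C/c2ccc(OCOC)cc2)CC(=NNS(=O)(=O)c2ccc(C)cc2)CCc2ccc(OCOC)cc2)c(OCOC)c1
F8 | step 9 | 2-[(1E,3R)-1,7-bis[4-(methoxymethoxy)phenyl]hept-1-en-3-yl]-5-methoxy-1,3-bis(methoxymethoxy)benzene | COc1cc(OCOC)c([C@@H](/C=C/c2ccc(OCOC)cc2)CCCCc2ccc(OCOC)cc2)c(OCOC)c1
F9 | step 9 | ring A aryllithium of F8 | COc1cc(OCOC)c([C@@H](/C=C/c2ccc(OCOC)cc2)CCCCc2ccc(OCOC)cc2)c(OCOC)c1[Li]
F10 | step 9 | (E)-N-methoxy-N-methyl-3-[4-(methoxymethoxy)phenyl]prop-2-enamide | CON(C)C(=O)/C=C/c1ccc(OCOC)cc1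
F11 | step 9 | pentakis-MOM ether of the target | COc1cc(OCOC)c([C@@H](/C=C/c2ccc(OCOC)cc2)CCCCc2ccc(OCOC)cc2)c(OCOC)c1C(=O)/C=C/c1ccc(OCOC)cc1
F12 | step 8 | (E)-7-[4-(methoxymethoxy)phenyl]hept-2-enoic acid | OC(=O)/C=C/CCCCc1ccc(OCOC)cc1
F13 | step 8 | mixed pivalic anhydride of F12 | CC(C)(C)C(=O)OC(=O)/C=C/CCCCc1ccc(OCOC)cc1
F14 | step 8 | (R)-3-[(E)-7-[4-(methoxymethoxy)phenyl]hept-2-enoyl]-4-phenyloxazolidin-2-one | O=C1OC[C@@H](c2ccccc2)N1C(=O)/C=C/CCCCc1ccc(OCOC)cc1
F15 | step 8 | 1-[(E)-2-bromoethenyl]-4-(methoxymethoxy)benzene | COCOc1ccc(/C=C/Br)cc1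
F16 | step 8 | [(E)-2-[4-(methoxymethoxy)phenyl]ethenyl]magnesium bromide | COCOc1ccc(/C=C/[Mg]Br)cc1
F17 | step 8 | (R)-3-[(3S)-7-[4-(methoxymethoxy)phenyl]-3-[(E)-2-[4-(methoxymethoxy)phenyl]ethenyl]heptanoyl]-4-phenyloxazolidin-2-one | O=C1OC[C@@H](c2ccccc2)N1C(=O)C[C@@H](/C=C/c1ccc(OCOC)cc1)CCCCc1ccc(OCOC)cc1
F18 | step 10 | tris(trimethylsilyl) ether of the target | COc1cc(O)c([C@@H](/C=C/c2ccc(O[Si](C)(C)C)cc2)CCCCc2ccc(O[Si](C)(C)C)cc2)c(O)c1C(=O)/C=C/c1ccc(O[Si](C)(C)C)cc1
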